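**Plan**

1. Retrosynthesis first cuts, in the cyclohexanetrione ring, the bond between the ring carbon that carries the side chain and one of its two neighbouring carbonyl carbons (the ring closure). It then cuts the bond between the other neighbouring carbonyl and its CMe2 carbon, which leads back to an aryl lactone and a C8 keto ester.
2. Further back: the two benzyl ethers, the aryl–acyl bond, the C4–H bond of a coumarin (reduction) and the pyranone ring (Pechmann).
3. Forward: the pyranone ring is fused onto methylphloroglucinol (step 1) and reduced (step 2), acylation and benzylation follow, and the cyclohexanetrione ring arises in step 6 while the lactone ring opens. Hydrogenolysis ends the route.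
4. Stereochemistry: the single stereocentre is set in step 2 by ligand-controlled CuH conjugate reduction of the coumarin C3=C4 bond. No later step makes or breaks a bond at that carbon.
5. Enabling feature: the phenolic oxygen ortho to the benzylic stereocentre closes a six-membered aryl lactone, O–C(=O)–CH2–CH(iBu)–C(ar)–C(ar), an activated acyl donor that already holds the future trione ring carbon and one of its carbonyls. In the C(=O)–CMe2–C(=O)–CMe2–C(=O) array both interposed carbons are quaternary, so the CH2 next to the stereocentre is the only chain carbon that can enolise and close the ring.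

Key step: step 6

Assumption 1: the Pechmann lactonisation is taken to use the less hindered C5 hydroxyl of 1 and to give the 6-methyl coumarin 3. The 8-methyl isomer, if formed, runs through the same steps to the same target, because the lactone oxygen ends as a free phenol.

Assumption 2: (S)-DTBM-SEGPHOS is taken as the ligand antipode that gives the 4R lactone. If a test reduction shows the opposite sense, the (R)-ligand is used and nothing else changes.

**Route**

Step 1
Reactants: 1 2-methylbenzene-1,3,5-triol; 2 ethyl 5-methyl-3-oxohexanoate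
Product: 3 5,7-dihydroxy-6-methyl-4-(2-methylpropyl)-2H-chromen-2-one
Conditions: MeSO3H, 0 °C → rt
Reagents that add atoms: none
Why: Pechmann condensation, in which the protonated keto group of 2 alkylates one of the two equivalent ring CH positions of 1 and lactonisation with loss of ethanol and water fuses the pyranone ring, as in the preparation of 5,7-dihydroxy-4-alkylcoumarins from phloroglucinols and β-keto esters; no stereocentre is formed.

Step 2
Reactants: 3 5,7-dihydroxy-6-methyl-4-(2-methylpropyl)-2H-chromen-2-one
Product: 6 (4R)-5,7-dihydroxy-6-methyl-4-(2-methylpropyl)-3,4-dihydro-2H-chromen-2-one, via bis-TMS coumarin 4 (not isolated), via silyl ketene acetal 5 (not isolated)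
Conditions: HMDS, (NH4)2SO4 (cat.), MeCN, 80 °C, then evaporate; Cu(OAc)2·H2O (5 mol%), (S)-DTBM-SEGPHOS (5 mol%), (EtO)2MeSiH (3 equiv), toluene, 0 °C → rt; 1 M HCl, THF, rt
Reagents that add atoms: none
Why: Copper hydride catalysed asymmetric conjugate reduction of a β,β-disubstituted unsaturated lactone (Buchwald–Lipshutz type, as used on 4-substituted coumarins), in which the bisphosphine-bound Cu–H delivers hydride to one face of C4 and so sets the only stereocentre as 4R; the transient TMS ethers keep the phenols from quenching Cu–H, and the adduct rests as silyl ketene acetal 5, which shields the aryl lactone from 1,2-reduction until the acidic work-up.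

Step 3
Reactants: 6 (4R)-5,7-dihydroxy-6-methyl-4-(2-methylpropyl)-3,4-dihydro-2H-chromen-2-one; 7 3-phenylpropanoyl chloride
Product: 8 (4R)-5,7-dihydroxy-6-methyl-4-(2-methylpropyl)-8-(3-phenylpropanoyl)-3,4-dihydro-2H-chromen-2-one
Conditions: AlCl3 (4 equiv), 1,2-dichloroethane/PhNO2, 0 → 40 °C; ice/HCl
Reagents that add atoms: none
Why: Friedel–Crafts acylation (with Fries transfer of any O-acyl product) at C8, the only unsubstituted ring carbon, as in the C8 acylation of 5,7-dihydroxy-4-alkylcoumarins with AlCl3; the stereocentre is not touched.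

Step 4
Reactants: 8 (4R)-5,7-dihydroxy-6-methyl-4-(2-methylpropyl)-8-(3-phenylpropanoyl)-3,4-dihydro-2H-chromen-2-one
Product: 9 (4R)-5,7-bis(benzyloxy)-6-methyl-4-(2-methylpropyl)-8-(3-phenylpropanoyl)-3,4-dihydro-2H-chromen-2-one
Conditions: BnBr (3 equiv), Cs2CO3 (3 equiv), n-Bu4NI (cat.), dry DMF, rt → 40 °C
Reagents that add atoms: benzyl bromide, BrCc1ccccc1
Why: Williamson ether synthesis under anhydrous conditions, which should benzylate both caesium phenolates faster than they can attack the lactone; the two ethers keep the ring out of its phenolate and dienone forms in step 6.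

Step 5
Reactants: 10 2,2,4,4-tetramethylcyclobutane-1,3-dione
Product: 11 methyl 2,2,4-trimethyl-3-oxopentanoate
Conditions: NaOMe (2 mol%), MeOH, 0 °C → rt; AcOH quench
Reagents that add atoms: methanol, CO
Why: Alkoxide-induced retro-Claisen ring opening of the strained four-membered 1,3-dione (the known methanolysis of dimethylketene dimer), in which methoxide adds to one carbonyl, the ring C–C bond breaks with release of strain to the ketone enolate, and methanol protonates it and returns methoxide.

Step 6
Reactants: 9 (4R)-5,7-bis(benzyloxy)-6-methyl-4-(2-methylpropyl)-8-(3-phenylpropanoyl)-3,4-dihydro-2H-chromen-2-one; 11 methyl 2,2,4-trimethyl-3-oxopentanoate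
Product: 14 2-[(1S)-1-[4,6-bis(benzyloxy)-2-hydroxy-5-methyl-3-(3-phenylpropanoyl)phenyl]-3-methylbutyl]-3-hydroxy-4,4,6,6-tetramethylcyclohex-2-ene-1,5-dione, via lithium enolate 12 (not isolated), via seco keto ester phenolate 13 (not isolated)
Conditions: 11 (3.5 equiv), LDA (3.3 equiv, commercial solution), THF, −78 → 0 °C; then 9, −78 → 0 °C; then t-BuOK (2 equiv), 0 °C → rt; cold 1 M HCl
Reagents that add atoms: none
Why: The fully substituted lithium enolate 12 adds to the aryl lactone carbonyl of 9 and the tetrahedral intermediate expels the phenolate that is chelated to the neighbouring ketone, which gives 13 (crossed Claisen acylation, the ring oxygen serving as traceless tether and leaving group); t-BuOK then removes a proton from the CH2 between the stereocentre and the new ketone, and this enolate attacks the methyl ester (Dieckmann condensation), after which loss of methoxide and deprotonation of the acidic trione make the sequence irreversible. The closest known reaction types are the acylation of ketone enolates by phenyl esters and dihydrocoumarins and the Dieckmann closure of 5-oxo esters to cyclohexane-1,3-diones. The cyclohexanetrione ring closes in the 6-(enolexo)-exo-trig mode, and the two gem-dimethyl groups hold the chain in the folded conformer that this needs. No stereocentre is formed; the benzylic centre keeps its configuration because no bond to it is made or broken, and once the trione exists it is held as its enolate, which cannot leave as a carbanion. The step needs C- over O-acylation and a single site of enolisation: both carbons between the carbonyl groups are quaternary, an enol lactone from O-closure would be reopened by methoxide and returned to the C-acyl product, and an enolate of the aryl ketone can add to the lactone only reversibly, since loss of the ring oxygen from that adduct would leave a five-atom bridge across meta positions of the benzene ring.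

Step 7
Reactants: 14 2-[(1S)-1-[4,6-bis(benzyloxy)-2-hydroxy-5-methyl-3-(3-phenylpropanoyl)phenyl]-3-methylbutyl]-3-hydroxy-4,4,6,6-tetramethylcyclohex-2-ene-1,5-dione
Product: 15 2-[(1S)-3-methyl-1-[2,4,6-trihydroxy-3-methyl-5-(3-phenylpropanoyl)phenyl]butyl]-3-hydroxy-4,4,6,6-tetramethylcyclohex-2-ene-1,5-dione
Conditions: H2 (1 atm), 10% Pd/C, EtOAc, rt
Reagents that add atoms: none
Why: Hydrogenolysis of the two benzyl aryl ethers over Pd/C in a neutral medium, which avoids the acid that would cyclise a phenol onto the trione and the base that could reverse the benzylic C–C bond; the hindered, hydrogen-bonded aryl ketone and the stereocentre should stay as they are.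

**Compound list**

1 | 2-methylbenzene-1,3,5-triol | Cc1c(O)cc(O)cc1O | starting material
2 | ethyl 5-methyl-3-oxohexanoate | CCOC(=O)CC(=O)CC(C)C | starting material
3 | 5,7-dihydroxy-6-methyl-4-(2-methylpropyl)-2H-chromen-2-one | O=C1C=C(CC(C)C)c2c(O)c(C)c(O)cc2O1 | intermediate
4 | 6-methyl-4-(2-methylpropyl)-5,7-bis(trimethylsilyloxy)-2H-chromen-2-one (formed in the flask) | O=C1C=C(CC(C)C)c2c(O[Si](C)(C)C)c(C)c(O[Si](C)(C)C)cc2O1 | intermediate
5 | (4R)-2-[diethoxy(methyl)silyl]oxy-6-methyl-4-(2-methylpropyl)-5,7-bis(trimethylsilyloxy)-4H-chromene (formed in the flask) | CCO[Si](C)(OCC)OC1=C[C@@H](CC(C)C)c2c(O[Si](C)(C)C)c(C)c(O[Si](C)(C)C)cc2O1 | intermediate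
6 | (4R)-5,7-dihydroxy-6-methyl-4-(2-methylpropyl)-3,4-dihydro-2H-chromen-2-one | O=C1C[C@@H](CC(C)C)c2c(O)c(C)c(O)cc2O1 | intermediate
7 | 3-phenylpropanoyl chloride | O=C(Cl)CCc1ccccc1 | starting material
8 | (4R)-5,7-dihydroxy-6-methyl-4-(2-methylpropyl)-8-(3-phenylpropanoyl)-3,4-dihydro-2H-chromen-2-one | O=C1C[C@@H](CC(C)C)c2c(O)c(C)c(O)c(C(=O)CCc3ccccc3)c2O1 | intermediate
9 | (4R)-5,7-bis(benzyloxy)-6-methyl-4-(2-methylpropyl)-8-(3-phenylpropanoyl)-3,4-dihydro-2H-chromen-2-one | O=C1C[C@@H](CC(C)C)c2c(OCc3ccccc3)c(C)c(OCc3ccccc3)c(C(=O)CCc3ccccc3)c2O1 | intermediate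
10 | 2,2,4,4-tetramethylcyclobutane-1,3-dione | CC1(C)C(=O)C(C)(C)C1=O | starting material
11 | methyl 2,2,4-trimethyl-3-oxopentanoate | COC(=O)C(C)(C)C(=O)C(C)C | intermediate
12 | lithium 1-methoxy-2,2,4-trimethyl-1-oxopent-3-en-3-olate, the lithium enolate of 11 (formed in the flask) | [Li+].[O-]C(=C(C)C)C(C)(C)C(=O)OC | intermediate
13 | lithium phenolate of methyl (7R)-7-[4,6-bis(benzyloxy)-2-hydroxy-5-methyl-3-(3-phenylpropanoyl)phenyl]-2,2,4,4,9-pentamethyl-3,5-dioxodecanoate (formed in the flask) | COC(=O)C(C)(C)C(=O)C(C)(C)C(=O)C[C@@H](CC(C)C)c1c(OCc2ccccc2)c(C)c(OCc2ccccc2)c(C(=O)CCc2ccccc2)c1[O-].[Li+] | intermediate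
14 | 2-[(1S)-1-[4,6-bis(benzyloxy)-2-hydroxy-5-methyl-3-(3-phenylpropanoyl)phenyl]-3-methylbutyl]-3-hydroxy-4,4,6,6-tetramethylcyclohex-2-ene-1,5-dione | Cc1c(OCc2ccccc2)c(C(=O)CCc2ccccc2)c(O)c([C@H](CC(C)C)C2=C(O)C(C)(C)C(=O)C(C)(C)C2=O)c1OCc1ccccc1 | intermediate
15 | 2-[(1S)-3-methyl-1-[2,4,6-trihydroxy-3-methyl-5-(3-phenylpropanoyl)phenyl]butyl]-3-hydroxy-4,4,6,6-tetramethylcyclohex-2-ene-1,5-dione | Cc1c(O)c(C(=O)CCc2ccccc2)c(O)c([C@H](CC(C)C)C2=C(O)C(C)(C)C(=O)C(C)(C)C2=O)c1O | target

**Step count**

Total steps: 7. Longest linear sequence: 6 (steps 1, 2, 3, 4, 6, 7); step 5 is a one-step side branch.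

**Steps most likely to fail**

Step 6. The hindered, fully substituted enolate may transfer a proton to the lactone or the aryl ketone instead of adding to the lactone carbonyl, or alkoxide may cleave the non-enolisable 1,3-diketone (retro-Claisen) before the ring closes. The fallback sets out from 9, returns at 14, and replaces the ester-level acylation by an aldehyde-level addition. 9 is reduced with DIBAL-H (1.05 equiv, toluene, −78 °C) to the lactol F1; the doubly ortho-flanked aryl ketone is expected to resist one equivalent at this temperature. F1 is added to lithium enolate 12 (3 equiv, THF, −78 °C), whose first equivalent opens the lactol to the phenolate aldehyde, and a cold quench gives the aldol F2. Dess–Martin periodinane with NaHCO3 oxidises the carbinol to the neutral diketo ester F3. t-BuOK in THF at 0 °C then closes F3 by the same Dieckmann condensation to 14.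

Step 2. Hydride delivery may be slow or poorly face-selective at a β-carbon that is crowded by the peri silyloxy group and deactivated by two oxygen donors, and the aryl lactone may be over-reduced. The fallback sets out from 3, returns at 6, and replaces asymmetric catalysis by resolution. 3 is hydrogenated (H2, Pd/C, AcOH) to the racemic lactone F4. F4 is opened with (R)-1-phenylethanamine (toluene, 60 °C) to two diastereomeric phenol amides, and the (3R) amide F5 is separated from its (3S) epimer F6 by crystallisation or chromatography. Heating F5 with TsOH in toluene re-closes the lactone with loss of the amine and gives 6.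

Step 4. O-alkylation of the hydrogen-bonded, doubly flanked C7 phenol may stay incomplete, and a phenolate may open the lactone during a long reaction. The fallback sets out from 8, returns at 15, and does without protecting groups. 8 is converted to its dilithium bis-phenolate (LiHMDS, 2 equiv, THF, −78 °C) and added to lithium enolate 12 (3 equiv). The unprotected seco keto ester F7 forms as its trilithium phenolate and is closed with t-BuOK at or below 0 °C in the same flask. Acidification gives 15 directly, and steps 4 and 7 fall away.

**Further compounds**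

F1 | step 6 | (4R)-5,7-bis(benzyloxy)-6-methyl-4-(2-methylpropyl)-8-(3-phenylpropanoyl)-3,4-dihydro-2H-chromen-2-ol (both anomers) | OC1C[C@@H](CC(C)C)c2c(OCc3ccccc3)c(C)c(OCc3ccccc3)c(C(=O)CCc3ccccc3)c2O1
F2 | step 6 | methyl (7R)-7-[4,6-bis(benzyloxy)-2-hydroxy-5-methyl-3-(3-phenylpropanoyl)phenyl]-5-hydroxy-2,2,4,4,9-pentamethyl-3-oxodecanoate (both C5 epimers) | COC(=O)C(C)(C)C(=O)C(C)(C)C(O)C[C@@H](CC(C)C)c1c(OCc2ccccc2)c(C)c(OCc2ccccc2)c(C(=O)CCc2ccccc2)c1O
F3 | step 6 | methyl (7R)-7-[4,6-bis(benzyloxy)-2-hydroxy-5-methyl-3-(3-phenylpropanoyl)phenyl]-2,2,4,4,9-pentamethyl-3,5-dioxodecanoate | COC(=O)C(C)(C)C(=O)C(C)(C)C(=O)C[C@@H](CC(C)C)c1c(OCc2ccccc2)c(C)c(OCc2ccccc2)c(C(=O)CCc2ccccc2)c1O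
F4 | step 2 | racemic 5,7-dihydroxy-6-methyl-4-(2-methylpropyl)-3,4-dihydro-2H-chromen-2-one | O=C1CC(CC(C)C)c2c(O)c(C)c(O)cc2O1
F5 | step 2 | (3R)-5-methyl-N-[(1R)-1-phenylethyl]-3-(2,4,6-trihydroxy-3-methylphenyl)hexanamide | C[C@@H](NC(=O)C[C@@H](CC(C)C)c1c(O)cc(O)c(C)c1O)c1ccccc1
F6 | step 2 | (3S)-5-methyl-N-[(1R)-1-phenylethyl]-3-(2,4,6-trihydroxy-3-methylphenyl)hexanamide | C[C@@H](NC(=O)C[C@H](CC(C)C)c1c(O)cc(O)c(C)c1O)c1ccccc1
F7 | step 4 | methyl (7R)-2,2,4,4,9-pentamethyl-3,5-dioxo-7-[2,4,6-trihydroxy-3-methyl-5-(3-phenylpropanoyl)phenyl]decanoate | COC(=O)C(C)(C)C(=O)C(C)(C)C(=O)C[C@@H](CC(C)C)c1c(O)c(C)c(O)c(C(=O)CCc2ccccc2)c1O
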